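(The runs were generated by integration on assumed constants.)

The constants stay hidden, so the flask is reckoned from its end state, using the charges and readings alone.

| flask | electrophile | nucleophile | free base | remark | time |
|---|---|---|---|---|---|
| Saturday's | 0.25 M | 0.50 M | 0.55 M | run made earlier |  |
| Tuesday's | 1 M | 0.50 M | 0.55 M | run made earlier |  |
| flask | 0.50 M | 0.500 M | 0.550 M |  | 10 d |

| run | time / d | electrophile / % | target / % |
|---|---|---|---|
| Saturday's | 1.04 | 51.6 | 37.0 |
| Saturday's | 1.67 | 39.6 | 40.3 |
| Saturday's | 2.00 | 36.0 | 38.4 |
| Saturday's | 3.00 | 29.4 | 38.6 |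
| Saturday's | 5.00 | 24.6 | 37.3 |
| Saturday's | 8.00 | 20.5 | 36.8 |
| Saturday's | 12.0 | 18.1 | 34.7 |
| Tuesday's | 0.625 | 79.3 | 18.9 |
| Tuesday's | 1.67 | 72.0 | 22.4 |
| Tuesday's | 3.00 | 72.1 | 21.1 |
| Tuesday's | 5.00 | 71.3 | 23.3 |
| Tuesday's | 8.00 | 68.8 | 24.4 |
| Tuesday's | 10.0 | 70.3 | 27.0 |
| Tuesday's | 12.0 | 69.3 | 28.9 |

(scatter of a reading: 1 percentage point)

- the earlier runs do not show how much of nucleophile is bound; that part of a forecast is a guess

- part of the electrophile that has reacted at 10 d
- share of the unused nucleophile that is free and not bound as protonated nucleophile, at 10 d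

Take more electrophile to use no less in amount. Tuesday's run, with the larger charge, then bounds the flask from above: at 10.0 d it had used 59.4% of this flask's electrophile charge. Saturday's run at 8.00 d bounds it from below with 39.7%.

A count gives a figure inside this bracket. If each electrophile used costs two nucleophiles, one reacting and one protonated, nucleophile is the limiting reagent, and the nucleophile ceiling, half the nucleophile charge as a fraction of the electrophile charge, is 50.0%. Approach is early: Tuesday's electrophile went from 72.0% at 1.67 d to just 70.3% at 10.0 d. Tuesday's ceiling of 25.0% was passed, though, so the count is no firm cap, and this reckoning keeps the bracket from 39.7% to 59.4%, with 50.0% as its estimate.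

The forecast gives 50% used, at the ceiling and inside the bracket, and 5% of the unused nucleophile free, holding that “Each turnover therefore removes about two nucleophiles”.

The flask gives 51.1% and 2.38%.

    nucleophile + acid set free ⇌ protonated nucleophile, settled at all times (K = 1100 /M)
    nucleophile + target → over-reaction product (k = 0.0740 /M/h)
    acid set free + free base ⇌ salt of the base (K = 3.80 /M, k = 4.50 /M/h)
    free base ⇌ dormant form (K = 0.440, k = 0.0320 /h)
    electrophile + nucleophile → acid set free + target (k = 0.0860 /M/h)

The ceiling counts one nucleophile bound per electrophile used, but each over-reaction product costs one more, and each acid set free or salt of the base spares one. In this flask at 10.0 d, these stand at 14.3% and 17.3% of the electrophile charge, close enough to leave 51.1% near 50.0%. The neighbour flask with 0.30 M of nucleophile has a ceiling of 30.0%, with 5.87% against 15.0%. Half that surplus, less the free nucleophile's share, gives 34.3%, and that flask used 34.3%.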